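**Plan**

1. Retrosynthetic cuts, last to first: the two ester C–O bonds; C2–OH back to a C2 ketone, which comes from 1,2-transposition of a C1 ketone; C8=CH2 back to a C8 ketone; C6–H back to the C6–O bond of a temporary C19→C6 γ-lactone.
2. Strategic cut: ring B at C5–C6 and C9–C10, by one intramolecular Diels–Alder reaction of a C6=C7–C8(OSi)=C9 diene with the C5=C10 enone of a ring A acid; the partners are joined by an enol ester C19–O–C6.
3. Feature that allows it: the C4 carboxyl carbon (C19) stands on the same (α) face of ring A as C6 and C9 and is 1,3 to C6, and C8 ends as an sp2 carbon, so the ester tether and the C8 oxygen can both be removed without trace.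
4. Forward order: ring A acid 5 and dienyl boronate 14 are made separately and joined as enol ester 15; the cycloaddition closes ring B and the temporary lactone; then tether release, conjugate reduction, methylenation, carbonyl transposition, ketone reduction and saponification.
5. Stereochemistry: C4 from a catalytic asymmetric Michael addition; C5, C10 (cis fusion) and C9 from the tethered endo cycloaddition, relayed from C4; C2 from hydride attack anti to two syn-axial methyl groups; the 13E alkene from a syn-carbocupration.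

Key step: step 11

Remark: labdane numbering is used (C1–C10 decalin, C17 exocyclic methylene carbon, C18 methyl on C4, C19 carboxyl carbon on C4, C20 methyl on C10, C11–C16 side chain), β is the face of C20, and the target is read as the 5,10-cis-fused (2S,4R,5S,9R,10R) isomer, so every bicyclic compound below has 4β-CH3, 4α-C19, 5β-H, 9β-H (side chain α) and 10β-CH3.

**Route**

Step 1
Reactants: 1 ethyl 2-methyl-3-oxopropanoate; 2 pent-1-en-3-one
Product: 3 ethyl (2R)-2-formyl-2-methyl-5-oxoheptanoate
Conditions: cinchona-derived bifunctional thiourea (10 mol %), toluene, −20 °C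
Reagents that add atoms: none
Why: Organocatalytic asymmetric Michael addition of an enolised α-substituted formyl ester to a vinyl ketone, in which the chiral ion pair shields one enolate face and sets the quaternary C4; the quinidine- or the pseudoenantiomeric quinine-derived catalyst is chosen so that the R centre results.

Step 2
Reactants: 3 ethyl (2R)-2-formyl-2-methyl-5-oxoheptanoate
Product: 4 ethyl (1R)-1,3-dimethyl-4-oxocyclohex-2-ene-1-carboxylate
Conditions: p-TsOH·H2O (5 mol %), toluene, reflux, Dean–Stark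
Reagents that add atoms: none
Why: Acid-catalysed intramolecular aldol condensation (Robinson-type ring closure), in which only the enol of the ethyl branch can reach the non-enolisable aldehyde through a six-membered ring, so the 2-methyl enone forms and the quaternary centre cannot epimerise.

Step 3
Reactants: 4 ethyl (1R)-1,3-dimethyl-4-oxocyclohex-2-ene-1-carboxylate
Product: 5 (1R)-1,3-dimethyl-4-oxocyclohex-2-ene-1-carboxylic acid
Conditions: LiOH·H2O, THF/H2O, 50 °C; then 1 M HCl
Reagents that add atoms: lithium hydroxide, [Li+].[OH-]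
Why: Saponification of the ethyl ester should leave the enone and the quaternary centre untouched.

Step 4
Reactants: 6 2-(3-chloropropyl)-1,3-dioxolane; 7 methyl but-2-ynoate
Product: 9 methyl (2E)-6-(1,3-dioxolan-2-yl)-3-methylhex-2-enoate, via Grignard reagent 8 (not isolated)
Conditions: Mg, THF, 50 °C; CuBr·SMe2 (1 equiv), −78 °C; 7, −78 °C; MeOH, −78 °C; aq NH4Cl
Reagents that add atoms: none
Why: The Grignard reagent is transmetalated to an organocopper that adds syn across the ynoate at −78 °C, and protonation with retention should give the E enoate (chain trans to the ester), which fixes the C13=C14 geometry.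

Step 5
Reactants: 9 methyl (2E)-6-(1,3-dioxolan-2-yl)-3-methylhex-2-enoate
Product: 10 methyl (2E)-3-methyl-7-oxohept-2-enoate
Conditions: 1 M HCl, THF, rt
Reagents that add atoms: water, O
Why: Acid hydrolysis of the dioxolane frees the aldehyde while the enoate is inert.

Step 6
Reactants: 10 methyl (2E)-3-methyl-7-oxohept-2-enoate
Product: 11 methyl (2E)-7-hydroxy-3-methylnon-2-en-8-ynoate (racemic carbinol)
Conditions: ethynylmagnesium bromide (1.1 equiv), THF, −78 °C; aq NH4Cl
Reagents that add atoms: ethynylmagnesium bromide, C#C[Mg]Br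
Why: Chemoselective 1,2-addition of the alkynyl Grignard reagent to the aldehyde, the β,β-disubstituted enoate ester being much slower at −78 °C; the carbinol centre is removed in step 8.

Step 7
Reactants: 11 methyl (2E)-7-hydroxy-3-methylnon-2-en-8-ynoate
Product: 12 methyl (2E,8E)-7-hydroxy-3-methyl-9-(4,4,5,5-tetramethyl-1,3,2-dioxaborolan-2-yl)nona-2,8-dienoate
Conditions: B2pin2 (1.05 equiv), CuCl (5 mol %), Xantphos (5 mol %), NaOtBu (10 mol %), MeOH (2 equiv), THF, rt
Reagents that add atoms: bis(pinacolato)diboron, CC1(C)OB(OC1(C)C)B1OC(C)(C)C(C)(C)O1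
Why: Copper-catalysed protoboration (syn addition of copper–boryl to the terminal alkyne, then protonolysis) should give the linear E alkenyl boronate, the trisubstituted enoate being too hindered for conjugate borylation at room temperature.

Step 8
Reactants: 12 methyl (2E,8E)-7-hydroxy-3-methyl-9-(4,4,5,5-tetramethyl-1,3,2-dioxaborolan-2-yl)nona-2,8-dienoate
Product: 13 methyl (2E,8E)-3-methyl-7-oxo-9-(4,4,5,5-tetramethyl-1,3,2-dioxaborolan-2-yl)nona-2,8-dienoate
Conditions: Dess–Martin periodinane, NaHCO3, CH2Cl2, 0 °C to rt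
Reagents that add atoms: none
Why: Dess–Martin oxidation of the allylic alcohol gives the β-boryl enone, and alkenyl boronates are stable to this oxidant.

Step 9
Reactants: 13 methyl (2E,8E)-3-methyl-7-oxo-9-(4,4,5,5-tetramethyl-1,3,2-dioxaborolan-2-yl)nona-2,8-dienoate
Product: 14 methyl (2E,6Z,8E)-7-[(tert-butyldimethylsilyl)oxy]-3-methyl-9-(4,4,5,5-tetramethyl-1,3,2-dioxaborolan-2-yl)nona-2,6,8-trienoate
Conditions: TBSOTf (1.2 equiv), Et3N (2 equiv), CH2Cl2, −78 to 0 °C
Reagents that add atoms: tert-butyldimethylsilyl trifluoromethanesulfonate, CC(C)(C)[Si](C)(C)OS(=O)(=O)C(F)(F)F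
Why: Soft enolisation towards the only α-CH2 should give the Z silyl enol ether, which places the alkyl chain outside on the s-cis diene; doing this before the union keeps the ring A ketone away from enolising conditions.

Step 10
Reactants: 5 (1R)-1,3-dimethyl-4-oxocyclohex-2-ene-1-carboxylic acid; 14 methyl (2E,6Z,8E)-7-[(tert-butyldimethylsilyl)oxy]-3-methyl-9-(4,4,5,5-tetramethyl-1,3,2-dioxaborolan-2-yl)nona-2,6,8-trienoate
Product: 15 (1E,3Z,7E)-3-[(tert-butyldimethylsilyl)oxy]-9-methoxy-7-methyl-9-oxonona-1,3,7-trien-1-yl (1R)-1,3-dimethyl-4-oxocyclohex-2-ene-1-carboxylate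
Conditions: Cu(OAc)2 (2 equiv), Et3N (3 equiv), DMAP (0.2 equiv), 4 Å MS, CH2Cl2, dry air, rt
Reagents that add atoms: none
Why: Chan–Lam-type oxidative copper-mediated C–O coupling of a carboxylic acid with an alkenyl boronate proceeds with retention and should give the E enol ester, which is the tether.

Step 11
Reactants: 15 (1E,3Z,7E)-3-[(tert-butyldimethylsilyl)oxy]-9-methoxy-7-methyl-9-oxonona-1,3,7-trien-1-yl (1R)-1,3-dimethyl-4-oxocyclohex-2-ene-1-carboxylate
Product: 16 methyl 8-[(tert-butyldimethylsilyl)oxy]-1-oxo-17-norlabda-7,13E-dien-15-oate 19,6α-lactone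
Conditions: toluene (0.01 M), BHT (10 mol %), 150 °C, sealed tube
Reagents that add atoms: none
Why: Thermal, concerted but asynchronous intramolecular [4+2] cycloaddition of the (1E,3Z)-1-acyloxy-3-silyloxy diene C6=C7–C8=C9 onto the enone double bond C5=C10 forms C5–C6 and C9–C10; the closest known types are the type 1 intramolecular Diels–Alder reaction of ester-tethered 1,6,8-nonatrienes with a Z-disposed activating carbonyl and the endo addition of silyloxy dienes to 2-methylcyclohex-2-enones. Ring B is closed by the [4+2] event itself, suprafacially on both partners, and the temporary γ-lactone C4–C19–O–C6–C5 closes in the fused mode because the three-atom tether cannot span the bridged alternative. C5 and C10 arise cis (H-5 and C20 both β) by suprafacial addition to the ring alkene, and their absolute sense follows from C4, since the diene hangs from the α-C19 ester and can reach only the α face. C9 is set by the endo transition state (C1=O and the tether under the diene, cis-fused lactone) together with the Z enol ether, which holds C11 outside and so cis to C1 and trans to C20; C6 is a temporary centre with its oxygen α. The step needs regioselectivity against the electronic bias of the 3-silyloxy diene (secured by the tether), α-facial selectivity (tether), endo selectivity (Alder rule and the less strained cis lactone) and chemoselectivity for the enone over the remote, unactivated enoate.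

Step 12
Reactants: 16 methyl 8-[(tert-butyldimethylsilyl)oxy]-1-oxo-17-norlabda-7,13E-dien-15-oate 19,6α-lactone
Product: 18 dimethyl 1,8-dioxo-17-norlabda-6,13E-diene-15,19-dioate, via caesium carboxylate 17 (not isolated)
Conditions: CsF (3 equiv), DMF, 0 °C; then MeI (5 equiv), 0 °C to rt
Reagents that add atoms: iodomethane, CI
Why: Fluoride cleaves the silyl enol ether to the C8 enolate, which expels the β-carboxylate at C6 (E1cB) and so opens the temporary lactone; methylating the carboxylate in situ prevents its re-addition to the enone.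

Step 13
Reactants: 18 dimethyl 1,8-dioxo-17-norlabda-6,13E-diene-15,19-dioate
Product: 19 dimethyl 1,8-dioxo-17-norlabd-13E-ene-15,19-dioate
Conditions: [(Ph3P)CuH]6 (0.4 equiv), H2O (5 equiv), THF/benzene, rt
Reagents that add atoms: none
Why: Copper hydride conjugate reduction delivers hydride to C6 of the cis-disubstituted enone and the copper enolate is protonated at C7, while the saturated ketone, the esters and the β,β-disubstituted enoate should not react and C9 is not enolised.

Step 14
Reactants: 19 dimethyl 1,8-dioxo-17-norlabd-13E-ene-15,19-dioate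
Product: 20 dimethyl 1-oxolabda-8(17),13E-diene-15,19-dioate
Conditions: Zn/CH2Br2/TiCl4 reagent (preformed in THF), CH2Cl2, 0 °C to rt
Reagents that add atoms: dibromomethane, BrCBr
Why: Lombardo–Takai methylenation is non-basic and should convert the C8 ketone into the exocyclic methylene without epimerising C9, the C1 ketone next to the quaternary C10 and the esters being much slower.

Step 15
Reactants: 20 dimethyl 1-oxolabda-8(17),13E-diene-15,19-dioate
Product: 21 dimethyl 1-[(trifluoromethanesulfonyl)oxy]labda-1,8(17),13E-triene-15,19-dioate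
Conditions: KN(SiMe3)2 (1.1 equiv), THF, −78 °C; PhNTf2 (1.2 equiv), −78 to 0 °C; aq NH4Cl
Reagents that add atoms: N-phenylbis(trifluoromethanesulfonimide), O=S(=O)(N(c1ccccc1)S(=O)(=O)C(F)(F)F)C(F)(F)F
Why: The ketone can be deprotonated only at C2 because C10 is quaternary, and O-triflation of the potassium enolate gives the C1 enol triflate.

Step 16
Reactants: 21 dimethyl 1-[(trifluoromethanesulfonyl)oxy]labda-1,8(17),13E-triene-15,19-dioate
Product: 23 dimethyl 2-oxolabda-8(17),13E-diene-15,19-dioate, via enamine 22 (not isolated)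
Conditions: Pd(OAc)2 (10 mol %), P(4-MeOC6H4)3 (25 mol %), norbornene (50 mol %), 4-(benzoyloxy)morpholine (1.5 equiv), i-PrOH (3 equiv), Cs2CO3 (2.5 equiv), 1,4-dioxane, 100 °C; then 1 M HCl, THF, rt
Reagents that add atoms: water, O
Why: Palladium/norbornene (Catellani-type) relay, in which oxidative addition at C1, norbornene insertion, palladation of the vinylic C2–H, amination at C2 by the N–O electrophile, norbornene extrusion and ipso hydride termination give the C2 enamine, whose hydrolysis is the known route to a 1,2-transposed ketone.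

Step 17
Reactants: 23 dimethyl 2-oxolabda-8(17),13E-diene-15,19-dioate
Product: 24 dimethyl 2β-hydroxylabda-8(17),13E-diene-15,19-dioate
Conditions: Li[(s-Bu)3BH] (1.2 equiv), THF, −78 to 0 °C; aq NH4Cl
Reagents that add atoms: none
Why: In the ring A chair that keeps C9 equatorial the C4 and C10 methyl groups are syn-axial and block the β face of the C2 ketone, so the bulky hydride should attack from the α face (equatorial attack) and give the 2β (axial) alcohol, the esters and the enoate being inert at low temperature.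

Step 18
Reactants: 24 dimethyl 2β-hydroxylabda-8(17),13E-diene-15,19-dioate
Product: 25 2β-hydroxylabda-8(17),13E-diene-15,19-dioic acid (target)
Conditions: LiOH·H2O (10 equiv), THF/MeOH/H2O, 60 °C; then 1 M HCl to pH 3
Reagents that add atoms: lithium hydroxide, [Li+].[OH-]
Why: Saponification of both methyl esters (the neopentyl C19 ester being the slower) should give the diacid, since C4 is quaternary and the 2β-hydroxyl is trans to C19 and cannot lactonise.

**Compound list**

1 | ethyl 2-methyl-3-oxopropanoate | CCOC(=O)C(C)C=O | starting material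
2 | pent-1-en-3-one | CCC(=O)C=C | starting material
3 | ethyl (2R)-2-formyl-2-methyl-5-oxoheptanoate | CCC(=O)CC[C@](C)(C=O)C(=O)OCC | intermediate
4 | ethyl (1R)-1,3-dimethyl-4-oxocyclohex-2-ene-1-carboxylate | CC1=C[C@](C)(C(=O)OCC)CCC1=O | intermediate
5 | (1R)-1,3-dimethyl-4-oxocyclohex-2-ene-1-carboxylic acid | CC1=C[C@](C)(C(=O)O)CCC1=O | intermediate
6 | 2-(3-chloropropyl)-1,3-dioxolane | ClCCCC1OCCO1 | starting material
7 | methyl but-2-ynoate | CC#CC(=O)OC | starting material
8 | [3-(1,3-dioxolan-2-yl)propyl]magnesium chloride | Cl[Mg]CCCC1OCCO1 | intermediate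
9 | methyl (2E)-6-(1,3-dioxolan-2-yl)-3-methylhex-2-enoate | COC(=O)/C=C(\C)CCCC1OCCO1 | intermediate
10 | methyl (2E)-3-methyl-7-oxohept-2-enoate | COC(=O)/C=C(\C)CCCC=O | intermediate
11 | methyl (2E)-7-hydroxy-3-methylnon-2-en-8-ynoate, racemic at C7 | COC(=O)/C=C(\C)CCCC(O)C#C | intermediate
12 | methyl (2E,8E)-7-hydroxy-3-methyl-9-(4,4,5,5-tetramethyl-1,3,2-dioxaborolan-2-yl)nona-2,8-dienoate, racemic at C7 | COC(=O)/C=C(\C)CCCC(O)/C=C/B1OC(C)(C)C(C)(C)O1 | intermediate
13 | methyl (2E,8E)-3-methyl-7-oxo-9-(4,4,5,5-tetramethyl-1,3,2-dioxaborolan-2-yl)nona-2,8-dienoate | COC(=O)/C=C(\C)CCCC(=O)/C=C/B1OC(C)(C)C(C)(C)O1 | intermediate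
14 | methyl (2E,6Z,8E)-7-[(tert-butyldimethylsilyl)oxy]-3-methyl-9-(4,4,5,5-tetramethyl-1,3,2-dioxaborolan-2-yl)nona-2,6,8-trienoate | COC(=O)/C=C(\C)CC/C=C(\O[Si](C)(C)C(C)(C)C)/C=C/B1OC(C)(C)C(C)(C)O1 | intermediate
15 | (1E,3Z,7E)-3-[(tert-butyldimethylsilyl)oxy]-9-methoxy-7-methyl-9-oxonona-1,3,7-trien-1-yl (1R)-1,3-dimethyl-4-oxocyclohex-2-ene-1-carboxylate | CC1=C[C@](C)(C(=O)O/C=C/C(O[Si](C)(C)C(C)(C)C)=C/CC/C(C)=C/C(=O)OC)CCC1=O | intermediate
16 | methyl 8-[(tert-butyldimethylsilyl)oxy]-1-oxo-17-norlabda-7,13E-dien-15-oate 19,6α-lactone (4β-CH3, 5β-H, 6β-H, 9β-H, 10β-CH3; cis-fused decalin, cis-fused γ-lactone) | CC(C)(C)[Si](C)(C)OC1=C[C@H]3[C@H]2[C@](C)(C(=O)CC[C@@]2(C)C(=O)O3)[C@@H]1CC/C(C)=C/C(=O)OC | intermediate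
17 | caesium salt (at C19) of 15-methyl hydrogen 1,8-dioxo-17-norlabda-6,13E-diene-15,19-dioate (4β-CH3, 5β-H, 9β-H, 10β-CH3) | O=C1C=C[C@H]2[C@](C)(C(=O)CC[C@@]2(C)C(=O)[O-])[C@@H]1CC/C(C)=C/C(=O)OC.[Cs+] | intermediate
18 | dimethyl 1,8-dioxo-17-norlabda-6,13E-diene-15,19-dioate (4β-CH3, 5β-H, 9β-H, 10β-CH3) | O=C1C=C[C@H]2[C@](C)(C(=O)CC[C@@]2(C)C(=O)OC)[C@@H]1CC/C(C)=C/C(=O)OC | intermediate
19 | dimethyl 1,8-dioxo-17-norlabd-13E-ene-15,19-dioate (4β-CH3, 5β-H, 9β-H, 10β-CH3) | O=C1CC[C@H]2[C@](C)(C(=O)CC[C@@]2(C)C(=O)OC)[C@@H]1CC/C(C)=C/C(=O)OC | intermediate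
20 | dimethyl 1-oxolabda-8(17),13E-diene-15,19-dioate (4β-CH3, 5β-H, 9β-H, 10β-CH3) | C=C1CC[C@H]2[C@](C)(C(=O)CC[C@@]2(C)C(=O)OC)[C@@H]1CC/C(C)=C/C(=O)OC | intermediate
21 | dimethyl 1-[(trifluoromethanesulfonyl)oxy]labda-1,8(17),13E-triene-15,19-dioate (4β-CH3, 5β-H, 9β-H, 10β-CH3) | C=C1CC[C@H]2[C@](C)(C(OS(=O)(=O)C(F)(F)F)=CC[C@@]2(C)C(=O)OC)[C@@H]1CC/C(C)=C/C(=O)OC | intermediate
22 | dimethyl 2-(morpholin-4-yl)labda-1,8(17),13E-triene-15,19-dioate (4β-CH3, 5β-H, 9β-H, 10β-CH3) | C=C1CC[C@H]2[C@](C)(C=C(N3CCOCC3)C[C@@]2(C)C(=O)OC)[C@@H]1CC/C(C)=C/C(=O)OC | intermediate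
23 | dimethyl 2-oxolabda-8(17),13E-diene-15,19-dioate (4β-CH3, 5β-H, 9β-H, 10β-CH3) | C=C1CC[C@H]2[C@](C)(CC(=O)C[C@@]2(C)C(=O)OC)[C@@H]1CC/C(C)=C/C(=O)OC | intermediate
24 | dimethyl 2β-hydroxylabda-8(17),13E-diene-15,19-dioate (4β-CH3, 5β-H, 9β-H, 10β-CH3) | C=C1CC[C@H]2[C@](C)(C[C@H](O)C[C@@]2(C)C(=O)OC)[C@@H]1CC/C(C)=C/C(=O)OC | intermediate
25 | 2β-hydroxylabda-8(17),13E-diene-15,19-dioic acid (4β-CH3, 4α-CO2H, 5β-H, 9β-H, 10β-CH3), i.e. the (2S,4R,5S,9R,10R) diacid | C=C1CC[C@H]2[C@](C)(C[C@H](O)C[C@@]2(C)C(=O)O)[C@@H]1CC/C(C)=C/C(=O)O | target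

**Totals and risks**

Total step count: 18. Longest linear sequence: 15 steps (steps 4 to 18, from 6 and 7).

Steps most likely to fail:

Step 11. The cycloaddition may stall, or lose its endo preference and so scramble C9, because the tether forces the 3-silyloxy diene to bond against its electronic bias; the silyl dienol ether may also decay on long heating.

Step 10. The dienyl boronate may protodeboronate, or its silyl dienol ether may be degraded under the copper/air conditions. The fallback forms the enol ester C–O bond by O-acylation of a preformed dienolate and sets out from 11 and 5. Alcohol 11 is oxidised (Dess–Martin periodinane) to methyl (2E)-3-methyl-7-oxonon-2-en-8-ynoate F1. DABCO-catalysed conjugate addition of acetic acid gives methyl (2E,8E)-9-acetoxy-3-methyl-7-oxonona-2,8-dienoate F2. TBSOTf/Et3N gives methyl (2E,6Z,8E)-9-acetoxy-7-[(tert-butyldimethylsilyl)oxy]-3-methylnona-2,6,8-trienoate F3, with no competing ketone present. KOtBu (1 equiv, THF, −78 °C) removes the acetyl group to leave the potassium dienolate. This is acylated on oxygen by (1R)-1,3-dimethyl-4-oxocyclohex-2-ene-1-carbonyl fluoride F4 (from 5 with cyanuric fluoride and pyridine), and the route is rejoined at 15.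

Step 16. Oxidative addition and the norbornene relay may be slow at the hindered C1 triflate, or direct reduction to the C1=C2 alkene may compete. The fallback is the classical sulfur-mediated 1,2-carbonyl transposition and sets out from 20. Deprotonation with LiN(i-Pr)2 and sulfenylation with diphenyl disulfide give dimethyl 1-oxo-2-(phenylsulfanyl)labda-8(17),13E-diene-15,19-dioate F5 (either C2 epimer). NaBH4 gives dimethyl 1-hydroxy-2-(phenylsulfanyl)labda-8(17),13E-diene-15,19-dioate F6. Mesylation (MsCl, Et3N) and elimination with DBU give dimethyl 2-(phenylsulfanyl)labda-1,8(17),13E-triene-15,19-dioate F7. Hydrolysis of the vinyl sulfide (HgCl2, MeCN/H2O) returns the route at 23.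

Further compounds
F1 | step 10 | methyl (2E)-3-methyl-7-oxonon-2-en-8-ynoate | COC(=O)/C=C(\C)CCCC(=O)C#C
F2 | step 10 | methyl (2E,8E)-9-acetoxy-3-methyl-7-oxonona-2,8-dienoate | COC(=O)/C=C(\C)CCCC(=O)/C=C/OC(C)=O
F3 | step 10 | methyl (2E,6Z,8E)-9-acetoxy-7-[(tert-butyldimethylsilyl)oxy]-3-methylnona-2,6,8-trienoate | COC(=O)/C=C(\C)CC/C=C(\O[Si](C)(C)C(C)(C)C)/C=C/OC(C)=O
F4 | step 10 | (1R)-1,3-dimethyl-4-oxocyclohex-2-ene-1-carbonyl fluoride | CC1=C[C@](C)(C(F)=O)CCC1=O
F5 | step 16 | dimethyl 1-oxo-2-(phenylsulfanyl)labda-8(17),13E-diene-15,19-dioate (4β-CH3, 5β-H, 9β-H, 10β-CH3; C2 either epimer) | C=C1CC[C@H]2[C@](C)(C(=O)C(Sc3ccccc3)C[C@@]2(C)C(=O)OC)[C@@H]1CC/C(C)=C/C(=O)OC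
F6 | step 16 | dimethyl 1-hydroxy-2-(phenylsulfanyl)labda-8(17),13E-diene-15,19-dioate (4β-CH3, 5β-H, 9β-H, 10β-CH3; C1 and C2 either epimer) | C=C1CC[C@H]2[C@](C)(C(O)C(Sc3ccccc3)C[C@@]2(C)C(=O)OC)[C@@H]1CC/C(C)=C/C(=O)OC
F7 | step 16 | dimethyl 2-(phenylsulfanyl)labda-1,8(17),13E-triene-15,19-dioate (4β-CH3, 5β-H, 9β-H, 10β-CH3) | C=C1CC[C@H]2[C@](C)(C=C(Sc3ccccc3)C[C@@]2(C)C(=O)OC)[C@@H]1CC/C(C)=C/C(=O)OC
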